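**Retrosynthetic overview**
1. Target 17 ⇒ C3–CH2Ar bond: trans-selective alkylation of the enolate of (R)-lactone 10 with carbonate-protected vanillyl bromide 14, then removal of the carbonate.
2. Lactone 10 (the only ring made in the route) ⇒ oxidation and desilylative lactonisation of aldehyde 8.
3. Key disconnection, C4–CH2Ar of 8 ⇒ enantioselective photochemical radical–radical coupling between the benzylic C–H of 3,4,5-trimethoxytoluene 4 and the chiral iminium ion of enal 7.
4. Both arenes ⇒ p-cresol 1 by ortho-bromination and copper-catalysed methoxylation; enal 7 ⇒ cross-metathesis of crotonaldehyde 5 with allyl silyl ether 6.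

Assumption: the facial sense of step 4 follows the usual shielding model of diarylprolinol silyl ether catalysts (bond formation anti to the silyloxydiarylmethyl group), so the (R)-catalyst is taken to give (R)-8; the (S)-catalyst would be used if the opposite sense were found.

**Route**

Step 1
Reactants: 1 p-cresol (4-methylphenol)
Product: 2 2,6-dibromo-4-methylphenol
Conditions: Br2 (2.05 equiv), CH2Cl2, 0 °C to rt
Reagents that add atoms: bromine, BrBr
Why: Electrophilic aromatic bromination; the hydroxyl group directs to both ortho positions because the para position is blocked by the methyl group.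

Step 2
Reactants: 2 2,6-dibromo-4-methylphenol
Product: 4 3,4,5-trimethoxytoluene, via sodium 2,6-dimethoxy-4-methylphenolate 3 (not isolated)
Conditions: NaOMe (5 equiv), CuBr (10 mol %), DMF/MeOH, 110 °C; then MeI (4 equiv), 40 °C
Reagents that add atoms: sodium methoxide, C[O-].[Na+]; iodomethane, CI
Why: Ullmann-type copper-catalysed methoxylation of both aryl bromides on the phenolate, followed by Williamson O-methylation of the phenolate in the same pot.

Step 3
Reactants: 5 (E)-but-2-enal (crotonaldehyde); 6 allyloxy(tert-butyl)dimethylsilane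
Product: 7 (E)-4-[(tert-butyldimethylsilyl)oxy]but-2-enal
Conditions: second-generation Hoveyda–Grubbs catalyst RuCl2(H2IMes)(=CH-C6H4-2-OiPr) (2.5 mol %), 5 (3 equiv), CH2Cl2, 40 °C
Reagents that add atoms: none
Why: Olefin cross-metathesis between a fast-reacting allyl ether and an electron-poor enal gives the E-enal selectively, driven by loss of propene.

Step 4
Reactants: 4 3,4,5-trimethoxytoluene; 7 (E)-4-[(tert-butyldimethylsilyl)oxy]but-2-enal
Product: 8 (R)-4-[(tert-butyldimethylsilyl)oxy]-3-(3,4,5-trimethoxybenzyl)butanal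
Conditions: 4 (5 equiv, excess recovered), (R)-2-{bis[3,5-bis(trifluoromethyl)phenyl][(tert-butyldimethylsilyl)oxy]methyl}-4,4-difluoropyrrolidine (20 mol %), TFA (40 mol %), Zn(OTf)2 (50 mol %), MeCN, 405 nm LED, 0 °C, degassed
Reagents that add atoms: none
Why: Proposed new method: 7 condenses with the amine to a chiral iminium ion whose photoexcited state (or its charge-transfer complex with the very electron-rich arene 4) takes one electron from 4; the arene radical cation is deprotonated at the benzylic methyl by triflate or trifluoroacetate, and the 3,4,5-trimethoxybenzyl radical couples with the persistent β-enaminyl radical at the β-carbon on the face anti to the silyloxydiarylmethyl group, which sets C3 of 8 as (R) before enamine hydrolysis releases the catalyst; the closest known reaction type is the enantioselective photo-organocatalytic β-benzylation of aromatic enals with toluene derivatives through excited iminium ions, extended here to an aliphatic γ-silyloxy enal.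

Step 5
Reactants: 8 (R)-4-[(tert-butyldimethylsilyl)oxy]-3-(3,4,5-trimethoxybenzyl)butanal
Product: 10 (R)-4-(3,4,5-trimethoxybenzyl)dihydrofuran-2(3H)-one, via silyloxy acid 9 (not isolated)
Conditions: NaClO2, NaH2PO4, 2-methyl-2-butene (10 equiv), t-BuOH/H2O, 0 °C to rt; then 2 M HCl, THF, rt
Reagents that add atoms: sodium chlorite, [O-]Cl=O.[Na+]
Why: Pinnick oxidation (hypochlorous acid is scavenged by the alkene, protecting the electron-rich ring) followed by acid desilylation and spontaneous γ-lactonisation; the stereocenter is β to the carbonyl and is not touched.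

Step 6
Reactants: 1 p-cresol
Product: 11 2-bromo-4-methylphenol
Conditions: Br2 (1.0 equiv), CH2Cl2, −5 °C
Reagents that add atoms: bromine, BrBr
Why: Electrophilic aromatic monobromination ortho to the hydroxyl group, kept at the mono stage by stoichiometry and low temperature.

Step 7
Reactants: 11 2-bromo-4-methylphenol
Product: 12 2-methoxy-4-methylphenol (creosol)
Conditions: NaOMe (4 equiv), CuBr (10 mol %), DMF/MeOH, 110 °C; aqueous HCl work-up
Reagents that add atoms: sodium methoxide, C[O-].[Na+]
Why: Ullmann-type copper-catalysed methoxylation of the aryl bromide on the phenolate.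

Step 8
Reactants: 12 2-methoxy-4-methylphenol
Product: 13 tert-butyl (2-methoxy-4-methylphenyl) carbonate
Conditions: Boc2O (1.2 equiv), DMAP (5 mol %), MeCN, rt
Reagents that add atoms: di-tert-butyl dicarbonate, CC(C)(C)OC(=O)OC(=O)OC(C)(C)C
Why: DMAP-catalysed O-acylation of the phenol gives an aryl carbonate that masks the phenol and lowers the electron density of the ring for the next step.

Step 9
Reactants: 13 tert-butyl (2-methoxy-4-methylphenyl) carbonate
Product: 14 4-(bromomethyl)-2-methoxyphenyl tert-butyl carbonate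
Conditions: NBS (1.05 equiv), AIBN (5 mol %), PhCF3, 80 °C
Reagents that add atoms: N-bromosuccinimide, O=C1CCC(=O)N1Br
Why: Wohl–Ziegler radical benzylic bromination; the carbonate-deactivated ring and the non-polar medium disfavour nuclear bromination.

Step 10
Reactants: 10 (R)-4-(3,4,5-trimethoxybenzyl)dihydrofuran-2(3H)-one; 14 4-(bromomethyl)-2-methoxyphenyl tert-butyl carbonate
Product: 16 tert-butyl {2-methoxy-4-[((3R,4R)-2-oxo-4-(3,4,5-trimethoxybenzyl)tetrahydrofuran-3-yl)methyl]phenyl} carbonate, via lithium enolate 15 (not isolated)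
Conditions: LiHMDS (1.05 equiv), THF, −78 °C, 30 min; then 14 (1.1 equiv), −78 to −40 °C
Reagents that add atoms: none
Why: SN2 alkylation of the lactone enolate; the benzyl bromide approaches anti to the C4 substituent, giving the trans (3R,4R) lactone, which is also the thermodynamic isomer.

Step 11
Reactants: 16 the carbonate-protected trans lactone
Product: 17 (3R,4R)-3-(4-hydroxy-3-methoxybenzyl)-4-(3,4,5-trimethoxybenzyl)dihydrofuran-2(3H)-one (target)
Conditions: TFA/CH2Cl2 (1:4), 0 °C, 1 h, dilute
Reagents that add atoms: none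
Why: Acidolysis of the aryl tert-butyl carbonate (loss of isobutene, then decarboxylation) frees the phenol without affecting the lactone, the methyl ethers or either stereocenter.

**Compound list**
1 | p-cresol (4-methylphenol) | Cc1ccc(O)cc1 | starting material
2 | 2,6-dibromo-4-methylphenol | Cc1cc(Br)c(O)c(Br)c1 | intermediate
3 | sodium 2,6-dimethoxy-4-methylphenolate | [Na+].[O-]c1c(OC)cc(C)cc1OC | intermediate (not isolated)
4 | 3,4,5-trimethoxytoluene (1,2,3-trimethoxy-5-methylbenzene) | COc1cc(C)cc(OC)c1OC | intermediate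
5 | (E)-but-2-enal (crotonaldehyde) | C/C=C/C=O | starting material
6 | allyloxy(tert-butyl)dimethylsilane (allyl alcohol carrying a TBS protecting group) | C=CCO[Si](C)(C)C(C)(C)C | starting material
7 | (E)-4-[(tert-butyldimethylsilyl)oxy]but-2-enal | O=C/C=C/CO[Si](C)(C)C(C)(C)C | intermediate
8 | (R)-4-[(tert-butyldimethylsilyl)oxy]-3-(3,4,5-trimethoxybenzyl)butanal | O=CC[C@H](CO[Si](C)(C)C(C)(C)C)Cc1cc(OC)c(OC)c(OC)c1 | intermediate
9 | (R)-4-[(tert-butyldimethylsilyl)oxy]-3-(3,4,5-trimethoxybenzyl)butanoic acid | OC(=O)C[C@H](CO[Si](C)(C)C(C)(C)C)Cc1cc(OC)c(OC)c(OC)c1 | intermediate (not isolated)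
10 | (R)-4-(3,4,5-trimethoxybenzyl)dihydrofuran-2(3H)-one | O=C1C[C@@H](Cc2cc(OC)c(OC)c(OC)c2)CO1 | intermediate
11 | 2-bromo-4-methylphenol | Cc1ccc(O)c(Br)c1 | intermediate
12 | 2-methoxy-4-methylphenol (creosol) | COc1cc(C)ccc1O | intermediate
13 | tert-butyl (2-methoxy-4-methylphenyl) carbonate | COc1cc(C)ccc1OC(=O)OC(C)(C)C | intermediate
14 | 4-(bromomethyl)-2-methoxyphenyl tert-butyl carbonate | COc1cc(CBr)ccc1OC(=O)OC(C)(C)C | intermediate
15 | lithium enolate of 10, lithium (R)-3-(3,4,5-trimethoxybenzyl)-2,3-dihydrofuran-5-olate | [Li+].[O-]C1=C[C@@H](Cc2cc(OC)c(OC)c(OC)c2)CO1 | intermediate (not isolated)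
16 | tert-butyl {2-methoxy-4-[((3R,4R)-2-oxo-4-(3,4,5-trimethoxybenzyl)tetrahydrofuran-3-yl)methyl]phenyl} carbonate | COc1cc(C[C@H]2C(=O)OC[C@@H]2Cc2cc(OC)c(OC)c(OC)c2)ccc1OC(=O)OC(C)(C)C | intermediate
17 | (3R,4R)-3-(4-hydroxy-3-methoxybenzyl)-4-(3,4,5-trimethoxybenzyl)dihydrofuran-2(3H)-one | COc1cc(C[C@H]2C(=O)OC[C@@H]2Cc2cc(OC)c(OC)c(OC)c2)ccc1O | target

**Totals**
Total step count: 11. Longest linear sequence: 6 steps (1 → 2 → 4 → 8 → 10 → 16 → 17, or 1 → 11 → 12 → 13 → 14 → 16 → 17).

**Steps most likely to fail, with fallbacks**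

Step 4 is the main risk. The aliphatic γ-silyloxy enal may absorb too weakly, may drift to the silyloxy dienamine, or may give low ee. The fallback sets the stereocenter by substrate control instead. It sets out from 4: the same benzylic radical is made by single-electron oxidation and deprotonation with 9-mesityl-10-methylacridinium tetrafluoroborate (5 mol %), 2,6-lutidine, MeCN, 450 nm. The radical adds in a Giese reaction to commercial (5R)-5-[(1R,2S,5R)-menthyloxy]furan-2(5H)-one, anti to the menthyloxy group, to give (4R,5R)-5-{[(1R,2S,5R)-2-isopropyl-5-methylcyclohexyl]oxy}-4-(3,4,5-trimethoxybenzyl)dihydrofuran-2(3H)-one F1. NaBH4/KOH in aqueous EtOH opens the pseudo-ester, releases menthol and reduces the aldehyde to potassium (R)-4-hydroxy-3-(3,4,5-trimethoxybenzyl)butanoate F2. Acidification with HCl closes the lactone and the route is rejoined at 10.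

Step 9 may give ring bromination para to the methoxy group, or lose the carbonate. The fallback introduces the methoxy group last, so that the radical bromination runs on a deactivated ring. It sets out from 11: Boc2O/DMAP gives 2-bromo-4-methylphenyl tert-butyl carbonate F3, and NBS/AIBN gives 2-bromo-4-(bromomethyl)phenyl tert-butyl carbonate F4. Alkylation of enolate 15 (from 10) with F4 gives (3R,4R)-3-[3-bromo-4-(tert-butoxycarbonyloxy)benzyl]-4-(3,4,5-trimethoxybenzyl)dihydrofuran-2(3H)-one F5. NaOMe/CuBr in DMF/MeOH at 100 °C then replaces the aryl bromide by methoxide and removes the carbonate in the same operation. Acidic work-up and a short DBU equilibration (the trans lactone is the thermodynamic isomer) bring the route back at 17.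

Step 10 may suffer acyl transfer from the aryl carbonate to the enolate, double alkylation, or decomposition of 14. The fallback replaces the SN2 alkylation by an aldol addition and ionic deoxygenation. It sets out from 14: N-methylmorpholine N-oxide in MeCN at rt oxidises the benzylic bromide to tert-butyl (4-formyl-2-methoxyphenyl) carbonate F6. Addition of enolate 15 at −78 °C, anti to the C4 substituent, gives (3S,4R)-3-{[4-(tert-butoxycarbonyloxy)-3-methoxyphenyl](hydroxy)methyl}-4-(3,4,5-trimethoxybenzyl)dihydrofuran-2(3H)-one F7 as a mixture of carbinol epimers. Et3SiH in TFA/CH2Cl2 at 0 °C removes the benzylic hydroxyl (through the oxygen-stabilised benzylic cation) and the carbonate together, and the route is rejoined at 17.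

**Further compounds**
F1 | step 4 | (4R,5R)-5-{[(1R,2S,5R)-2-isopropyl-5-methylcyclohexyl]oxy}-4-(3,4,5-trimethoxybenzyl)dihydrofuran-2(3H)-one | O=C1C[C@@H](Cc2cc(OC)c(OC)c(OC)c2)[C@H](O[C@@H]2C[C@H](C)CC[C@H]2C(C)C)O1
F2 | step 4 | potassium (R)-4-hydroxy-3-(3,4,5-trimethoxybenzyl)butanoate | [K+].[O-]C(=O)C[C@H](CO)Cc1cc(OC)c(OC)c(OC)c1
F3 | step 9 | 2-bromo-4-methylphenyl tert-butyl carbonate | Cc1ccc(OC(=O)OC(C)(C)C)c(Br)c1
F4 | step 9 | 2-bromo-4-(bromomethyl)phenyl tert-butyl carbonate | BrCc1ccc(OC(=O)OC(C)(C)C)c(Br)c1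
F5 | step 9 | (3R,4R)-3-[3-bromo-4-(tert-butoxycarbonyloxy)benzyl]-4-(3,4,5-trimethoxybenzyl)dihydrofuran-2(3H)-one | Brc1cc(C[C@H]2C(=O)OC[C@@H]2Cc2cc(OC)c(OC)c(OC)c2)ccc1OC(=O)OC(C)(C)C
F6 | step 10 | tert-butyl (4-formyl-2-methoxyphenyl) carbonate | COc1cc(C=O)ccc1OC(=O)OC(C)(C)C
F7 | step 10 | (3S,4R)-3-{[4-(tert-butoxycarbonyloxy)-3-methoxyphenyl](hydroxy)methyl}-4-(3,4,5-trimethoxybenzyl)dihydrofuran-2(3H)-one (carbinol epimers) | COc1cc(C(O)[C@H]2C(=O)OC[C@@H]2Cc2cc(OC)c(OC)c(OC)c2)ccc1OC(=O)OC(C)(C)C
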